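**Retrosynthetic overview**
- The last C–C bond made is C6–CH2(ring E). It is cut back to the 7-O-benzylic ether of the benzyl-protected arm (rings E, F, G), which rearranges by a Sc(OTf)3-promoted 1,3 O-to-C shift; four O-benzyl groups then fall to hydrogenolysis.
- The strategy rests on ring A: O7 is the free, acidic phenol para to the C4 carbonyl, while O5 is held in a hydrogen bond to C4=O, and C6 and C8 are the two ortho carbons of O7. Ring E has an oxygen ortho to the migrating CH2, so O7 leaves as a vinylogous carboxylate from an oxygen-stabilised benzylic cation that returns to C6 once C8 is filled.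
- C8–CH2(ring D) is made by the same shift from O7 one stage earlier. An iodine at C6, placed ortho to the 5-OH and removed afterwards, makes that first shift regiodefined.
- The arm: ring F–CH2–ring G is bought as 2,2'-methylenediphenol, the ring F carbon comes from a magnesium-mediated ortho-formylation, and ring E–CH2–ring F from a benzylic Suzuki coupling. Both ethers to O7 are made by Mitsunobu reaction, so no base reaches C2.
- No ring is formed in the route: rings A, B, C and the (S) centre at C2 come from (S)-pinocembrin, rings D to G from the aromatic building blocks.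

Key step: step 14

Assumption: a 7-O-benzylic ether of pinocembrin with both C6 and C8 free would rearrange to both carbons, and acid-catalysed benzylation of the bisphenol would go para as well as ortho, so a C6 iodine block and a formylation/Suzuki sequence are used; the four starting materials are taken as purchasable, (S)-pinocembrin as the natural enantiomer.

**Step 1**
Reactants: 1 2,2'-methylenediphenol
Product: 2 2-[2-(benzyloxy)benzyl]phenol
Conditions: BnBr (1.0 equiv), K2CO3 (1.0 equiv), acetone, reflux
Reagents that add atoms: benzyl bromide, BrCc1ccccc1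
Why: Williamson ether synthesis; the mono-phenoxide of the bisphenol is stabilised by the hydrogen bond from the neighbouring OH, so one equivalent of base and bromide should give mainly the mono-ether, which is separated from diol and bis-ether by chromatography.

**Step 2**
Reactants: 2 2-[2-(benzyloxy)benzyl]phenol
Product: 3 3-[2-(benzyloxy)benzyl]-2-hydroxybenzaldehyde
Conditions: MgCl2, Et3N, (CH2O)n, MeCN, reflux; then aq. HCl
Reagents that add atoms: paraformaldehyde (formaldehyde), C=O
Why: Magnesium-mediated ortho-formylation of a phenol (Casnati–Skattebøl reaction); the magnesium phenoxide delivers formaldehyde only to the single free ortho carbon of the phenol ring, the para carbon is not attacked, and a second formaldehyde takes the hydride to give the aldehyde.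

**Step 3**
Reactants: 3 3-[2-(benzyloxy)benzyl]-2-hydroxybenzaldehyde
Product: 4 2-(benzyloxy)-3-[2-(benzyloxy)benzyl]benzaldehyde
Conditions: BnBr, K2CO3, DMF, 60 °C
Reagents that add atoms: benzyl bromide, BrCc1ccccc1
Why: Williamson ether synthesis on the salicylaldehyde phenol, which in DMF should be alkylated despite its two ortho substituents.

**Step 4**
Reactants: 4 2-(benzyloxy)-3-[2-(benzyloxy)benzyl]benzaldehyde
Product: 5 {2-(benzyloxy)-3-[2-(benzyloxy)benzyl]phenyl}methanol
Conditions: NaBH4, THF–MeOH, 0 °C
Reagents that add atoms: none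
Why: Borohydride reduction of an aromatic aldehyde to the benzylic alcohol, with the benzyl ethers inert.

**Step 5**
Reactants: 5 {2-(benzyloxy)-3-[2-(benzyloxy)benzyl]phenyl}methanol
Product: 6 2-(benzyloxy)-1-(bromomethyl)-3-[2-(benzyloxy)benzyl]benzene
Conditions: CBr4, PPh3, CH2Cl2, 0 °C
Reagents that add atoms: carbon tetrabromide, BrC(Br)(Br)Br
Why: Appel bromination of a primary benzylic alcohol under neutral conditions, which spares the benzyl ethers; the bromide is used without long storage.

**Step 6**
Reactants: 7 2-(benzyloxy)-5-bromobenzaldehyde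
Product: 8 2-(benzyloxy)-5-(4,4,5,5-tetramethyl-1,3,2-dioxaborolan-2-yl)benzaldehyde
Conditions: B2pin2, PdCl2(dppf) (3 mol%), KOAc, dioxane, 85 °C
Reagents that add atoms: bis(pinacolato)diboron, CC1(C)OB(OC1(C)C)B1OC(C)(C)C(C)(C)O1
Why: Miyaura borylation of an aryl bromide, which tolerates the aldehyde and places boron para to the ring E oxygen.

**Step 7**
Reactants: 6 2-(benzyloxy)-1-(bromomethyl)-3-[2-(benzyloxy)benzyl]benzene; 8 2-(benzyloxy)-5-(4,4,5,5-tetramethyl-1,3,2-dioxaborolan-2-yl)benzaldehyde
Product: 9 2-(benzyloxy)-5-{2-(benzyloxy)-3-[2-(benzyloxy)benzyl]benzyl}benzaldehyde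
Conditions: PdCl2(dppf) (5 mol%), K2CO3, dioxane–H2O (10:1), 70 °C
Reagents that add atoms: none
Why: Suzuki–Miyaura coupling of a benzylic bromide with an arylboronate, which fixes the ring E–CH2–ring F bridge at defined carbons of both rings and so avoids the ortho/para question of a Friedel–Crafts benzylation.

**Step 8**
Reactants: 9 2-(benzyloxy)-5-{2-(benzyloxy)-3-[2-(benzyloxy)benzyl]benzyl}benzaldehyde
Product: 10 (2-(benzyloxy)-5-{2-(benzyloxy)-3-[2-(benzyloxy)benzyl]benzyl}phenyl)methanol (arm alcohol)
Conditions: NaBH4, THF–MeOH, 0 °C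
Reagents that add atoms: none
Why: Borohydride reduction of the aromatic aldehyde to the benzylic alcohol needed for the Mitsunobu reaction.

**Step 9**
Reactants: 11 (S)-pinocembrin [(2S)-5,7-dihydroxy-2-phenylchroman-4-one]; 12 2-(benzyloxy)benzyl alcohol
Product: 13 (2S)-7-{[2-(benzyloxy)benzyl]oxy}-5-hydroxy-2-phenylchroman-4-one
Conditions: PPh3, DIAD, THF, 0 °C → rt
Reagents that add atoms: none
Why: Mitsunobu etherification; only the acidic 7-OH should react because the 5-OH is tied to the C4 carbonyl, and the base-free conditions avoid opening to the chalcone, so C2 stays (S).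

**Step 10**
Reactants: 13 (2S)-7-{[2-(benzyloxy)benzyl]oxy}-5-hydroxy-2-phenylchroman-4-one
Product: 14 (2S)-7-{[2-(benzyloxy)benzyl]oxy}-5-hydroxy-6-iodo-2-phenylchroman-4-one
Conditions: BnMe3N+ ICl2− (1.05 equiv), CaCO3, CH2Cl2–MeOH, rt
Reagents that add atoms: benzyltrimethylammonium dichloroiodate, C[N+](C)(C)Cc1ccccc1.Cl[I-]Cl
Why: Electrophilic ortho-iodination of a free phenol, which in 5-hydroxy-7-alkoxy flavonoids should go to C6 next to the 5-OH; the mild buffered reagent should leave C8, the anisole-type ring and the benzylic ether alone.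

**Step 11**
Reactants: 14 (2S)-7-{[2-(benzyloxy)benzyl]oxy}-5-hydroxy-6-iodo-2-phenylchroman-4-one
Product: 15 (2S)-8-[2-(benzyloxy)benzyl]-5,7-dihydroxy-6-iodo-2-phenylchroman-4-one
Conditions: Sc(OTf)3 (10 mol%), 4 Å MS, CH2Cl2, 0.01 M, 0 °C → rt
Reagents that add atoms: none
Why: Lewis-acid-promoted 1,3 O-to-C shift of a benzyl aryl ether (benzyl ether to ortho-benzylphenol rearrangement); with C6 occupied by iodine, the ortho-benzyloxybenzyl cation can be recaptured only at C8.

**Step 12**
Reactants: 15 (2S)-8-[2-(benzyloxy)benzyl]-5,7-dihydroxy-6-iodo-2-phenylchroman-4-one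
Product: 16 (2S)-8-[2-(benzyloxy)benzyl]-5,7-dihydroxy-2-phenylchroman-4-one
Conditions: Bu3SnH (1.3 equiv), AIBN (10 mol%), PhMe, 80 °C; KF work-up
Reagents that add atoms: none
Why: Radical hydrodeiodination of an aryl iodide with tin hydride, a neutral chain reaction that should leave the ketone, the benzyl ether and C2 untouched.

**Step 13**
Reactants: 16 (2S)-8-[2-(benzyloxy)benzyl]-5,7-dihydroxy-2-phenylchroman-4-one; 10 (2-(benzyloxy)-5-{2-(benzyloxy)-3-[2-(benzyloxy)benzyl]benzyl}phenyl)methanol
Product: 17 (2S)-8-[2-(benzyloxy)benzyl]-7-[(2-(benzyloxy)-5-{2-(benzyloxy)-3-[2-(benzyloxy)benzyl]benzyl}benzyl)oxy]-5-hydroxy-2-phenylchroman-4-one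
Conditions: PPh3, DIAD, THF, 0 °C → rt
Reagents that add atoms: none
Why: Mitsunobu etherification of the acidic 7-OH with a primary benzylic alcohol, the chelated 5-OH staying free and C2 not exposed to base.

**Step 14**
Reactants: 17 (2S)-8-[2-(benzyloxy)benzyl]-7-[(2-(benzyloxy)-5-{2-(benzyloxy)-3-[2-(benzyloxy)benzyl]benzyl}benzyl)oxy]-5-hydroxy-2-phenylchroman-4-one
Product: 18 (2S)-8-[2-(benzyloxy)benzyl]-6-(2-(benzyloxy)-5-{2-(benzyloxy)-3-[2-(benzyloxy)benzyl]benzyl}benzyl)-5,7-dihydroxy-2-phenylchroman-4-one
Conditions: Sc(OTf)3 (20 mol%), 4 Å MS, CH2Cl2–PhMe (1:1), 0.005 M, −20 °C → rt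
Reagents that add atoms: none
Why: Sc(OTf)3 should bind the C4 carbonyl/5-OH chelate, which makes O7 a vinylogous carboxylate leaving group, so the O7–CH2 bond ionises to a contact pair of the ring A phenoxide and the ring E benzylic cation, stabilised as an oxocarbenium by its ortho benzyloxy oxygen; the cation is recaptured at C6 and loss of the C6 proton restores ring A. The closest known reaction type is the acid-promoted rearrangement of benzyl aryl ethers to ortho-benzylphenols, the Fries-like shift seen when alkoxybenzyl aryl ethers meet acid. No ring is closed and no stereocentre is formed; C2 lies outside the reacting system and the aprotic, base-free medium gives no path to the chalcone. The step needs C6 to win over the mono-oxygenated rings D, E, F, G and over transfer between molecules: C8 already carries the ring D benzyl group, so C6 is the only free ortho carbon of the phenoxide and is a phloroglucinol-type carbon far more nucleophilic than any anisole-type ring. The meta linkage of ring E keeps the cation away from its own rings F and G, and high dilution in a weakly polar solvent favours collapse inside the ion pair. The plain O-benzyl ethers should stay, since an unsubstituted benzyl cation and a simple phenoxide form a much poorer ion pair.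

**Step 15**
Reactants: 18 (2S)-8-[2-(benzyloxy)benzyl]-6-(2-(benzyloxy)-5-{2-(benzyloxy)-3-[2-(benzyloxy)benzyl]benzyl}benzyl)-5,7-dihydroxy-2-phenylchroman-4-one
Product: 19 (2S)-5,7-dihydroxy-8-(2-hydroxybenzyl)-6-{2-hydroxy-5-[2-hydroxy-3-(2-hydroxybenzyl)benzyl]benzyl}-2-phenylchroman-4-one (target)
Conditions: H2 (1 atm), 10% Pd/C, EtOAc–MeOH, rt
Reagents that add atoms: none
Why: Catalytic hydrogenolysis of four aryl benzyl ethers under neutral conditions, which should be faster than reduction of the ketone or cleavage of the C2–O1 bond when stopped at full conversion.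

**Compound list**
1 | 2,2'-methylenediphenol | Oc1ccccc1Cc1ccccc1O | starting material
2 | 2-[2-(benzyloxy)benzyl]phenol | Oc1ccccc1Cc1ccccc1OCc1ccccc1 | intermediate
3 | 3-[2-(benzyloxy)benzyl]-2-hydroxybenzaldehyde | O=Cc1cccc(Cc2ccccc2OCc2ccccc2)c1O | intermediate
4 | 2-(benzyloxy)-3-[2-(benzyloxy)benzyl]benzaldehyde | O=Cc1cccc(Cc2ccccc2OCc2ccccc2)c1OCc1ccccc1 | intermediate
5 | {2-(benzyloxy)-3-[2-(benzyloxy)benzyl]phenyl}methanol | OCc1cccc(Cc2ccccc2OCc2ccccc2)c1OCc1ccccc1 | intermediate
6 | 2-(benzyloxy)-1-(bromomethyl)-3-[2-(benzyloxy)benzyl]benzene | BrCc1cccc(Cc2ccccc2OCc2ccccc2)c1OCc1ccccc1 | intermediate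
7 | 2-(benzyloxy)-5-bromobenzaldehyde | O=Cc1cc(Br)ccc1OCc1ccccc1 | starting material
8 | 2-(benzyloxy)-5-(4,4,5,5-tetramethyl-1,3,2-dioxaborolan-2-yl)benzaldehyde | O=Cc1cc(B2OC(C)(C)C(C)(C)O2)ccc1OCc1ccccc1 | intermediate
9 | 2-(benzyloxy)-5-{2-(benzyloxy)-3-[2-(benzyloxy)benzyl]benzyl}benzaldehyde | O=Cc1cc(Cc2cccc(Cc3ccccc3OCc3ccccc3)c2OCc2ccccc2)ccc1OCc1ccccc1 | intermediate
10 | (2-(benzyloxy)-5-{2-(benzyloxy)-3-[2-(benzyloxy)benzyl]benzyl}phenyl)methanol | OCc1cc(Cc2cccc(Cc3ccccc3OCc3ccccc3)c2OCc2ccccc2)ccc1OCc1ccccc1 | intermediate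
11 | (S)-pinocembrin, (2S)-5,7-dihydroxy-2-phenylchroman-4-one | O=C1C[C@@H](c2ccccc2)Oc2cc(O)cc(O)c21 | starting material
12 | 2-(benzyloxy)benzyl alcohol | OCc1ccccc1OCc1ccccc1 | starting material
13 | (2S)-7-{[2-(benzyloxy)benzyl]oxy}-5-hydroxy-2-phenylchroman-4-one | O=C1C[C@@H](c2ccccc2)Oc2cc(OCc3ccccc3OCc3ccccc3)cc(O)c21 | intermediate
14 | (2S)-7-{[2-(benzyloxy)benzyl]oxy}-5-hydroxy-6-iodo-2-phenylchroman-4-one | O=C1C[C@@H](c2ccccc2)Oc2cc(OCc3ccccc3OCc3ccccc3)c(I)c(O)c21 | intermediate
15 | (2S)-8-[2-(benzyloxy)benzyl]-5,7-dihydroxy-6-iodo-2-phenylchroman-4-one | O=C1C[C@@H](c2ccccc2)Oc2c(Cc3ccccc3OCc3ccccc3)c(O)c(I)c(O)c21 | intermediate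
16 | (2S)-8-[2-(benzyloxy)benzyl]-5,7-dihydroxy-2-phenylchroman-4-one | O=C1C[C@@H](c2ccccc2)Oc2c(Cc3ccccc3OCc3ccccc3)c(O)cc(O)c21 | intermediate
17 | (2S)-8-[2-(benzyloxy)benzyl]-7-[(2-(benzyloxy)-5-{2-(benzyloxy)-3-[2-(benzyloxy)benzyl]benzyl}benzyl)oxy]-5-hydroxy-2-phenylchroman-4-one | O=C1C[C@@H](c2ccccc2)Oc2c(Cc3ccccc3OCc3ccccc3)c(OCc3cc(Cc4cccc(Cc5ccccc5OCc5ccccc5)c4OCc4ccccc4)ccc3OCc3ccccc3)cc(O)c21 | intermediate
18 | (2S)-8-[2-(benzyloxy)benzyl]-6-(2-(benzyloxy)-5-{2-(benzyloxy)-3-[2-(benzyloxy)benzyl]benzyl}benzyl)-5,7-dihydroxy-2-phenylchroman-4-one | O=C1C[C@@H](c2ccccc2)Oc2c(Cc3ccccc3OCc3ccccc3)c(O)c(Cc3cc(Cc4cccc(Cc5ccccc5OCc5ccccc5)c4OCc4ccccc4)ccc3OCc3ccccc3)c(O)c21 | intermediate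
19 | (2S)-5,7-dihydroxy-8-(2-hydroxybenzyl)-6-{2-hydroxy-5-[2-hydroxy-3-(2-hydroxybenzyl)benzyl]benzyl}-2-phenylchroman-4-one | O=C1C[C@@H](c2ccccc2)Oc2c(Cc3ccccc3O)c(O)c(Cc3cc(Cc4cccc(Cc5ccccc5O)c4O)ccc3O)c(O)c21 | target

**Step count**
Total: 15 steps. Longest linear sequence: 10 steps (steps 1, 2, 3, 4, 5, 7, 8, 13, 14, 15).

**Steps most likely to fail**

Step 14. The benzylic cation may escape from the ion pair and alkylate the mono-oxygenated rings of a second molecule, giving oligomers. Traces of water would return it to the 7-phenol, and the acid released may strip plain benzyl ethers. The fallback sets out from 16 and the arm alcohol 10 and leaves out ether 17. It is an intermolecular Friedel–Crafts benzylation, the usual way to C-benzylate 5,7-dihydroxyflavanones with ortho-oxygenated benzyl alcohols: alcohol 10 is added slowly to an excess of 16 with ZnCl2 in dioxane at 60–80 °C. C6 is the only free carbon of ring A, and the excess of nucleophile takes the place of ion-pair control. The fallback comes back to the route at 18.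

Step 11. The iodine may be lost or may migrate under the acid released (protodeiodination and re-iodination, or ipso attack), so that C6 is no longer blocked. The fallback sets out from 13 and drops the block, leaving out steps 10 to 12. Ether 13 is rearranged with Sc(OTf)3 under the conditions of step 11, and the C8 product 16 is separated by chromatography from its C6 isomer, (2S)-6-[2-(benzyloxy)benzyl]-5,7-dihydroxy-2-phenylchroman-4-one F1. This costs material but uses the same known shift. The fallback comes back to the route at 16.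

Step 15. Over-reduction may occur, by hydrogenolysis of the benzylic C2–O1 bond to the dihydrochalcone or by reduction of the C4 ketone, and the crowded ring F ether may cleave incompletely. The fallback sets out from 18 and removes the four benzyl groups without hydrogen: BCl3 with pentamethylbenzene as cation scavenger in CH2Cl2 at −78 °C, a Lewis-acid dealkylation of aryl benzyl ethers. It comes back to the route at the target 19.

**Further compounds**
F1 | step 11 | (2S)-6-[2-(benzyloxy)benzyl]-5,7-dihydroxy-2-phenylchroman-4-one | O=C1C[C@@H](c2ccccc2)Oc2cc(O)c(Cc3ccccc3OCc3ccccc3)c(O)c21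
F0 | step 14 | none | none
F0 | step 15 | none | none
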